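# Proposal: total synthesis of CNP0174688.1 by two chalcone isomerase ring closures and a Friedel–Crafts union

## The problem

The target is a biflavanoid in which C4 of a 7,8,3',4'-tetrahydroxyflavan-3-ol (the upper unit) is bonded to C6 of ring A of a 7,8,4'-trihydroxyflavan-3,4-diol (the lower unit). Each pyran ring carries three contiguous stereocentres: upper (2R,3R,4S), which is 2,3-cis-3,4-trans, and lower (2R,3R,4R), which is all-cis. Within one pyran ring C2 can direct C3 and C4, but the two rings are separated by an aryl–carbon bond and a benzene ring, so neither unit can set the absolute configuration of the other and each C2 needs its own source of asymmetry. In both units the 3-oxygen is cis to the 2-aryl group, the opposite of what oxidation of an enol ether next to a 2-aryl group delivers, so an inversion at C3 has to be planned twice. The molecule holds a catechol, two pyrogallol-type rings and a benzylic 4-hydroxyl; hot acid (ionisation at C4), base in air (phenol oxidation, ring opening) and hydrogenolysis (benzylic C–O bonds) are all excluded, which points to silyl ethers removed by fluoride. The enabling feature is lower ring A: it has no oxygen at C5, O1 is ortho to C4a, and lower C2 has the sense of a (2S)-flavanone. The lower O1–C2 bond is therefore the bond a chalcone isomerase makes from a 6'-deoxychalcone, and upper ring A shows the same pattern.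

## Retrosynthesis

**Protecting groups (23 from 22).** The last cut is through eight O–Si bonds. Compound 22 is the target with its seven phenols and the upper 3-hydroxyl as tert-butyldimethylsilyl (TBS) ethers. Silyl ethers are preferred to benzyl or methoxymethyl ethers because fluoride leaves the benzylic C4–O bond, the interflavanyl bond and the pyrogallol rings alone. The forward step needs a fluoride source that is neither strongly acidic nor strongly basic.

**Lower C4 and C3 (22 from 21, 20 and 17).** The lower C4–H bond is cut first (hydride addition to ketone 21), then the lower C3–O bond is reassigned (cis ester 21 from trans alcohol 20 by SN2), then the C3 oxygen is removed (20 from flavanone 17 by enol ether oxidation). The neighbouring cut, syn-dihydroxylation of a flav-3-ene, would place both oxygens trans to the 2-aryl group. The precursor 17 has one stereocentre in its lower half instead of three. The forward steps must give trans-selective α-hydroxylation, a clean inversion next to a carbonyl, and hydride delivery opposite the 3-substituent.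

**Silyl ethers on the dimer (17 from 16, 16 from 15).** The eight O–Si bonds of 17 are cut in two groups. The hindered lower 7-oxygen and the secondary upper 3-oxygen are the ones that need a silyl triflate (17 from 16). The six accessible phenolic oxygens are reached by the silyl chloride (16 from 15). Two stages keep the triflate away from the unprotected polyphenol. The oxidation and the inversion that follow need every phenol masked and only one free secondary alcohol.

**Key cut (15 from 14).** The lower O1–C2 bond is cut, which opens the lower pyranone to the 2'-hydroxychalcone 14. The alternatives at this point, conjugate arylation of a chromone (C2–aryl) or acylation of ring A (C4–C4a), would need chiral metal catalysts or strong Lewis acids on a protected, hindered dimer. The enzymatic closure works on the free polyphenol in water and makes the bond that biosynthesis makes. The lower half of 14 is achiral and one ring smaller. The forward step asks one thing: that the enzyme pocket accepts a substrate with a flavanyl group at C5' and a hydroxyl at C3'.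

**Interflavanyl bond (14 from 13, 13 from 10 + 12).** The four aryl silyl ethers of 13 are put back first. The bond between upper C4 and chalcone C5' (later lower C6) is then cut. It is formed by Friedel–Crafts alkylation of chalcone 12 with the benzylic cation from flavan-3,4-diol 10. Cutting here, with the chalcone already assembled, keeps all aldol chemistry away from the dimer. The 2,3-cis diol is the classical donor that gives the 3,4-trans product. The two fragments are of similar size. The demand on the forward step is high: the nucleophile is an acylated pyrogallol and weaker than the usual phenols, so it is used in excess, while the bulky silyl ethers next to C6 of 10 hold back self-condensation.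

**Upper unit (10 from 9, 8, 5, 4 and 3).** The upper unit has the same C2 sense and the same 2,3-cis relation as the lower unit, so the same three cuts apply: C4–H, C3–O, then O1–C2. This leads back through ketone ester 9, trans ketol 8 and silylated flavanone 5 to (2S)-isookanin 4 and okanin 3. The C4 configuration of 10 is irrelevant because C4 is ionised in the coupling. Dihydroxylation-based flavan-3-ol syntheses give 2,3-trans products and then need oxidation, reduction and C4 functionalisation, so this sequence is shorter. It also tests the enzyme and the inversion on a monomer before the dimer is committed.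

**Chalcones (3 from 1 + 2; 12 from 1 + 11).** Each Cα=Cβ bond is cut by aldol condensation logic. Gallacetophenone 1 supplies both pyrogallol rings; 3,4-dihydroxybenzaldehyde 2 and 4-hydroxybenzaldehyde 11 supply the two B rings. All three are commodity chemicals.

## Roads not taken

Alternative 1: The cut goes through upper O1–C2 and upper C3–C4, so the upper pyran ring is built around a methide carbon (upper C4) that already carries the future lower ring A.
- Forward step: sulfone A1 would lose sulfinate to give ortho-quinone methide A2. The enamine of benzyloxyacetaldehyde A3 with a chiral secondary amine would attack the methide carbon, and the phenoxide would close on the iminium carbon to give lactol A4.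
- Merits: the upper C4–aryl bond is in place with no regiochemical doubt, which is better than step 8 of the chosen plan, and two upper stereocentres come from one catalytic step.
- Weak points: C2 of A4 is only a lactol, so the catechol ring must be added as an aryl-metal and the ring re-closed at a benzylic carbon, where the 2,3-cis ether is the disfavoured outcome. The lower aryl group arrives as a plain tris(benzyloxy)phenyl ring, so an acyl group would have to be placed selectively on one of three similar rings. The benzyl ethers cannot be removed once an enone or a flavan-3,4-diol is present.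
- Comparison: for the upper unit alone the two plans are similar in length. Against the better regiocontrol of A4, the chosen plan sets a 2,3-cis problem solved by one inversion that is rehearsed on the monomer and reused for the lower unit.

Alternative 2: Lower ring A is the retron: C4a–C8a, C5–C6 and C7–C8 would form in one [2+2+2] event that also closes the lower pyran ring through the tether.
- Forward step: diyne A5 (terminal alkyne on lower C4, boryl ynol ether on the C2 oxygen, C2–C3–C4 triad already in the chain) and siloxyalkyne A6 on upper C4 would be joined by the rhodium complex A7, [Rh(cod)2]BF4, in the presence of a bisphosphine, to give A8.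
- Merits: in convergence and in the handling of the lower stereotriad (no inversion on a ring, no Friedel–Crafts step) this road is better than the chosen one.
- Weak points: A5 needs a syn,anti triol chain bearing two different and fragile alkynes. The third alkyne must insert into the rhodacycle formed from A7 in one orientation only. The propargylic, benzylic stereocentre of A6 is prone to epimerise. After the ring is made, the C–B bond must be oxidised and two kinds of silyl ether and eight benzyl ethers removed next to a benzylic 4-hydroxyl.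
- Comparison: the chosen plan sets against this sixteen steps from three commodity phenols with one kind of protecting group, and accepts in return the uncertain coupling of step 8 and two inversions.

Alternative 3: The cut is upper O1–C8a: the pyran oxygen is inserted into a carbocycle.
- Forward step: a peracid would convert indanone A9 into dihydrocoumarin A10 by migration of the electron-rich aryl carbon.
- Merits: the C4 stereocentre of A9 can come from reliable asymmetric conjugate arylation, and the oxygen insertion is regiospecific. On these two points it is at least as good as the chosen route.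
- Weak points: it solves only one bond of the upper unit. C2 (aryl addition to the lactone carbonyl), C3 (hydroxylation and a 2,3-cis closure) and the whole lower unit remain, again from a tris(benzyloxy)phenyl ring without an acyl handle and with benzyl ethers that must be exchanged.
- Comparison: the chosen plan reaches the complete upper unit in six steps and uses the same operations for the lower one.

Key step: step 10

Assumption: a recombinant legume type 2 chalcone isomerase (or a variant of it selected on 14) is taken to be available and to tolerate the 2',3',4'-trihydroxy ring; step 2 tests this on the monomer.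

Note on descriptors: TBS = tert-butyldimethylsilyl, TMS = trimethylsilyl. The CIP descriptor of upper C4 is S while the lower 7-oxygen carries hydrogen (13–16 and 23) and formally R while it carries silicon (17–22); the spatial arrangement (4-aryl trans to the 3-oxygen) is the same throughout.

## Route

Step 1
Reactants: 1 gallacetophenone [1-(2,3,4-trihydroxyphenyl)ethanone]; 2 3,4-dihydroxybenzaldehyde
Product: 3 okanin [(E)-3-(3,4-dihydroxyphenyl)-1-(2,3,4-trihydroxyphenyl)prop-2-en-1-one]
Conditions: HCl (ca. 1 M) in EtOH, rt, argon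
Reagents that add atoms: none
Why: Acid-catalysed Claisen–Schmidt condensation: the enol of 1 adds to the protonated aldehyde and the aldol loses water to the conjugated E-enone. The acylated pyrogallol ring and the catechol aldehyde are poor partners for Friedel–Crafts hydroxyalkylation, so free phenols are tolerated.

Step 2
Reactants: 3 okanin
Product: 4 (2S)-isookanin [(2S)-2-(3,4-dihydroxyphenyl)-7,8-dihydroxychroman-4-one]
Conditions: recombinant type 2 chalcone isomerase (Medicago sativa), KH2PO4/K2HPO4 buffer (50 mM, pH 7.0), 5% DMSO, ascorbic acid (2 mM), argon, 25 °C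
Reagents that add atoms: none
Why: Enzymatic intramolecular oxa-Michael addition of a 6'-deoxychalcone, the reaction this enzyme class performs on isoliquiritigenin; the active site delivers the 2'-phenoxide to one face of the enone and sets upper C2 as S. The step also tests the enzyme on the 2',3',4'-trihydroxy ring that returns in step 10.

Step 3
Reactants: 4 (2S)-isookanin
Product: 5 (2S)-2-[3,4-bis(TBS-oxy)phenyl]-7,8-bis(TBS-oxy)chroman-4-one
Conditions: TBSCl, imidazole, DMF, rt
Reagents that add atoms: tert-butyldimethylsilyl chloride, CC(C)(C)[Si](C)(C)Cl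
Why: Routine silylation of four phenols; imidazole does not open a flavanone that lacks a 5-hydroxyl, so C2 is not at risk.

Step 4
Reactants: 5 (2S)-tetrakis(TBS-oxy)flavanone
Product: 8 (2R,3R)-2-[3,4-bis(TBS-oxy)phenyl]-7,8-bis(TBS-oxy)-3-hydroxychroman-4-one (2,3-trans), via trimethylsilyl enol ether 6 (not isolated), via 3-trimethylsilyloxy ketone 7 (not isolated)
Conditions: (i) TMSOTf, Et3N, CH2Cl2, 0 °C, then hexane, filtration; (ii) mCPBA, CH2Cl2, −20 °C; (iii) citric acid, MeOH/THF, 0 °C
Reagents that add atoms: mCPBA, OOC(=O)c1cccc(Cl)c1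
Why: Rubottom oxidation: soft enolisation gives the 4-silyloxy-2H-chromene 6, the peracid epoxidises the face opposite the 2-aryl group, and silyl migration gives 7, whose TMS ether falls to mild acid. C3 is thereby set trans to C2 by substrate control, as is known for flavanone enol ethers.

Step 5
Reactants: 8 (2R,3R)-3-hydroxyflavanone derivative
Product: 9 (2R,3S)-2-[3,4-bis(TBS-oxy)phenyl]-7,8-bis(TBS-oxy)-4-oxochroman-3-yl 4-nitrobenzoate (2,3-cis)
Conditions: PPh3, DIAD, 4-nitrobenzoic acid, toluene, 0 °C to rt
Reagents that add atoms: 4-nitrobenzoic acid, OC(=O)c1ccc(cc1)[N+](=O)[O-]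
Why: Mitsunobu inversion of a secondary α-ketol: 4-nitrobenzoate displaces the oxyphosphonium group in an SN2 step accelerated by the adjacent carbonyl, entering on the face of the 2-aryl group to give the 2,3-cis ester. In the diequatorial half-chair neither H2 nor the 2-aryl group is antiperiplanar to the leaving group, which disfavours elimination and aryl shift.

Step 6
Reactants: 9 cis-3-(4-nitrobenzoyloxy)flavanone derivative
Product: 10 (2R,3R,4R)-2-[3,4-bis(TBS-oxy)phenyl]-7,8-bis(TBS-oxy)chromane-3,4-diol (2,3-cis-3,4-cis)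
Conditions: LiBH4, THF, −20 °C to rt
Reagents that add atoms: none
Why: Hydride reduction: LiBH4 attacks the C4 carbonyl from the face opposite the axial 3-acyloxy group, placing the 4-hydroxyl cis to O3 and to the 2-aryl group. On warming it also cleaves the activated ester by reduction.

Step 7
Reactants: 1 gallacetophenone; 11 4-hydroxybenzaldehyde
Product: 12 (E)-3-(4-hydroxyphenyl)-1-(2,3,4-trihydroxyphenyl)prop-2-en-1-one
Conditions: HCl (ca. 1 M) in EtOH, rt, argon
Reagents that add atoms: none
Why: The same acid-catalysed Claisen–Schmidt condensation as in step 1; the E-enone is the thermodynamic product of dehydration.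

Step 8
Reactants: 10 (2R,3R,4R)-flavan-3,4-diol derivative; 12 tetrahydroxychalcone
Product: 13 (E)-1-{5-[(2R,3R,4S)-2-[3,4-bis(TBS-oxy)phenyl]-7,8-bis(TBS-oxy)-3-hydroxychroman-4-yl]-2,3,4-trihydroxyphenyl}-3-(4-hydroxyphenyl)prop-2-en-1-one
Conditions: Sc(OTf)3 (10 mol%), 4 Å MS, MeCN/THF, 0 °C to rt; 12 in fivefold excess, the surplus recovered
Reagents that add atoms: none
Why: Lewis-acid-catalysed Friedel–Crafts alkylation of a phenol by a flavan-3,4-diol, the classical proanthocyanidin bond formation, in which the 4-hydroxyl of 10 leaves as water. Sc(OTf)3 ionises the benzylic 4-hydroxyl and the cation is attacked by C5' of 12 (ortho to 4'-OH, para to 2'-OH, the only doubly activated free position) trans to the axial 3-hydroxyl, which sets upper C4. The silyl ethers flanking C6 of 10 and the excess of 12 are meant to hold back self-condensation.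

Step 9
Reactants: 13 TBS-protected dimeric chalcone
Product: 14 (E)-1-{5-[(2R,3R,4S)-2-(3,4-dihydroxyphenyl)-3,7,8-trihydroxychroman-4-yl]-2,3,4-trihydroxyphenyl}-3-(4-hydroxyphenyl)prop-2-en-1-one
Conditions: Et3N·3HF, THF, rt, argon
Reagents that add atoms: none
Why: Fluoride cleavage of the four aryl silyl ethers; the slightly acidic amine–HF reagent forms no phenoxide, so the 2'-hydroxychalcone does not close non-selectively before it meets the enzyme.

Step 10
Reactants: 14 free dimeric chalcone
Product: 15 (2S)-6-[(2R,3R,4S)-2-(3,4-dihydroxyphenyl)-3,7,8-trihydroxychroman-4-yl]-7,8-dihydroxy-2-(4-hydroxyphenyl)chroman-4-one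
Conditions: recombinant type 2 chalcone isomerase (Medicago sativa wild type or a variant selected on 14), KH2PO4/K2HPO4 buffer (50 mM, pH 7.0), 10% DMSO, ascorbic acid (2 mM), argon, 25 °C
Reagents that add atoms: none
Why: Proposed new method: a chalcone isomerase is asked to accept a chalcone that carries a whole flavanyl unit at C5' and an extra hydroxyl at C3'; the expectation is that the enzyme binds the 4-hydroxycinnamoyl part and ring A as it binds isoliquiritigenin, that its active-site water and arginine network takes the proton of the 2'-hydroxyl, and that the 2'-phenoxide adds to the β-carbon of the enone from one face only, after which the enol tautomerises to the ketone. The closest known reaction is the type 2 chalcone isomerase cyclisation of 6'-deoxychalcones such as isoliquiritigenin to (2S)-flavanones, which step 2 applies to the monomer with the same ring A. The lower pyranone ring closes in the 6-endo-trig mode, forming O1–C2. The new stereocentre, lower C2, is fixed as S by the enzyme pocket and not by the upper unit, which is several bonds away. The step needs enantioface selectivity at the enone and chemoselectivity for the 2'-oxygen: only O2' can reach the β-carbon through a six-membered transition state, and the uncatalysed closure should be slow at pH 7 because the 2'-hydroxyl is held in a hydrogen bond to the carbonyl and no 6'-hydroxyl is present to speed it. The large substituent sits at C5', para to the reacting oxygen, so if the wild-type cleft does not take it, variants opened at that edge of ring A would be screened. Any (2R) material from the background reaction is a diastereomer of 15 and can be removed by chromatography.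

Step 11
Reactants: 15 dimeric (2S)-flavanone
Product: 16 hexakis-TBS ether of 15 (upper 7-, 8-, 3'- and 4'-oxygens and lower 8- and 4'-oxygens silylated; lower 7-hydroxyl and upper 3-hydroxyl free)
Conditions: TBSCl (6.5 equiv), imidazole, DMF, 0 °C to rt
Reagents that add atoms: tert-butyldimethylsilyl chloride, CC(C)(C)[Si](C)(C)Cl
Why: Phenol silylation as in step 3. The silyl chloride with imidazole does not reach the secondary 3-hydroxyl of a flavan-3-ol, here axial and flanked by two aryl-bearing carbons, and it should be slowest at the lower 7-hydroxyl, which lies between the 8-silyloxy group and the branched substituent on C6. Any material that takes a seventh silyl group at lower O7 converges on 17 in step 12.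

Step 12
Reactants: 16 hexakis-TBS flavanone
Product: 17 octakis-TBS ether of 15 (seven phenolic oxygens and the upper 3-oxygen silylated; lower 2S)
Conditions: TBSOTf (3 equiv), 2,6-lutidine, CH2Cl2, −40 to 0 °C
Reagents that add atoms: tert-butyldimethylsilyl triflate, CC(C)(C)[Si](C)(C)OS(=O)(=O)C(F)(F)F
Why: The silyl triflate reaches the two hindered hydroxyls that the chloride leaves. Hydroxyl silylation is much faster than enol silylation with this hindered base at low temperature, and lower C2 is not touched in either event. The upper 3-oxygen is masked so that only one secondary alcohol is present in step 14.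

Step 13
Reactants: 17 octakis-TBS flavanone
Product: 20 (2R,3R)-3-hydroxy derivative of 17 (lower unit 2,3-trans), via trimethylsilyl enol ether 18 (not isolated), via 3-trimethylsilyloxy ketone 19 (not isolated)
Conditions: (i) TMSOTf, Et3N, CH2Cl2, 0 °C, then hexane, filtration; (ii) mCPBA, CH2Cl2, −20 °C; (iii) citric acid, MeOH/THF, 0 °C
Reagents that add atoms: mCPBA, OOC(=O)c1cccc(Cl)c1
Why: Rubottom oxidation as in step 4: the peracid attacks the enol ether 18 opposite the 2-aryl group, so lower C3 is set trans to lower C2. The upper unit is remote and fully protected.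

Step 14
Reactants: 20 trans-3-hydroxyflavanone dimer
Product: 21 4-nitrobenzoate of the C3 epimer of 20 (lower unit 2R,3S; 2,3-cis)
Conditions: PPh3, DIAD, 4-nitrobenzoic acid, toluene, 0 °C to rt
Reagents that add atoms: 4-nitrobenzoic acid, OC(=O)c1ccc(cc1)[N+](=O)[O-]
Why: Mitsunobu inversion as in step 5: SN2 displacement at the carbon next to the carbonyl inverts lower C3 and gives the cis ester. The only other secondary oxygen, upper O3, is silylated.

Step 15
Reactants: 21 cis-3-(4-nitrobenzoyloxy)flavanone dimer
Product: 22 octakis-TBS ether of 23 with free lower (2R,3R,4R)-3,4-diol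
Conditions: LiBH4, THF, −20 °C to rt
Reagents that add atoms: none
Why: As in step 6, hydride adds to C4 from the face opposite the axial 3-acyloxy group, which gives the all-cis arrangement, and the ester is then cleaved reductively.

Step 16
Reactants: 22 octakis-TBS ether
Product: 23 (2R,3R,4R)-6-[(2R,3R,4S)-2-(3,4-dihydroxyphenyl)-3,7,8-trihydroxychroman-4-yl]-2-(4-hydroxyphenyl)chromane-3,4,7,8-tetrol (target)
Conditions: Et3N·3HF, THF/MeCN, rt to 40 °C, argon
Reagents that add atoms: none
Why: Global fluoride desilylation; the buffered reagent is neither acidic enough to ionise the benzylic 4-hydroxyl nor basic enough to make phenoxides, so lower C4 and the interflavanyl bond should be preserved. The hindered secondary silyl ether on upper O3 is the slowest to go and sets the reaction time.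

## Compound list

1 | gallacetophenone, 1-(2,3,4-trihydroxyphenyl)ethanone | CC(=O)c1ccc(O)c(O)c1O | starting material

2 | 3,4-dihydroxybenzaldehyde | O=Cc1ccc(O)c(O)c1 | starting material

3 | okanin, (E)-3-(3,4-dihydroxyphenyl)-1-(2,3,4-trihydroxyphenyl)prop-2-en-1-one | O=C(/C=C/c1ccc(O)c(O)c1)c1ccc(O)c(O)c1O | intermediate

4 | (2S)-isookanin, (2S)-2-(3,4-dihydroxyphenyl)-7,8-dihydroxychroman-4-one | O=C1C[C@@H](c2ccc(O)c(O)c2)Oc2c(O)c(O)ccc21 | intermediate

5 | (2S)-2-[3,4-bis(TBS-oxy)phenyl]-7,8-bis(TBS-oxy)chroman-4-one | O=C1C[C@@H](c2ccc(O[Si](C)(C)C(C)(C)C)c(O[Si](C)(C)C(C)(C)C)c2)Oc2c(O[Si](C)(C)C(C)(C)C)c(O[Si](C)(C)C(C)(C)C)ccc21 | intermediate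

6 | (2S)-2-[3,4-bis(TBS-oxy)phenyl]-7,8-bis(TBS-oxy)-4-(trimethylsilyloxy)-2H-chromene | C[Si](C)(C)OC1=C[C@@H](c2ccc(O[Si](C)(C)C(C)(C)C)c(O[Si](C)(C)C(C)(C)C)c2)Oc2c(O[Si](C)(C)C(C)(C)C)c(O[Si](C)(C)C(C)(C)C)ccc21 | intermediate (not isolated)

7 | (2R,3R)-2-[3,4-bis(TBS-oxy)phenyl]-7,8-bis(TBS-oxy)-3-(trimethylsilyloxy)chroman-4-one | O=C1[C@H](O[Si](C)(C)C)[C@@H](c2ccc(O[Si](C)(C)C(C)(C)C)c(O[Si](C)(C)C(C)(C)C)c2)Oc2c(O[Si](C)(C)C(C)(C)C)c(O[Si](C)(C)C(C)(C)C)ccc21 | intermediate (not isolated)

8 | (2R,3R)-2-[3,4-bis(TBS-oxy)phenyl]-7,8-bis(TBS-oxy)-3-hydroxychroman-4-one (2,3-trans) | O=C1[C@H](O)[C@@H](c2ccc(O[Si](C)(C)C(C)(C)C)c(O[Si](C)(C)C(C)(C)C)c2)Oc2c(O[Si](C)(C)C(C)(C)C)c(O[Si](C)(C)C(C)(C)C)ccc21 | intermediate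

9 | (2R,3S)-2-[3,4-bis(TBS-oxy)phenyl]-7,8-bis(TBS-oxy)-4-oxochroman-3-yl 4-nitrobenzoate (2,3-cis) | O=C1[C@@H](OC(=O)c2ccc(cc2)[N+](=O)[O-])[C@@H](c2ccc(O[Si](C)(C)C(C)(C)C)c(O[Si](C)(C)C(C)(C)C)c2)Oc2c(O[Si](C)(C)C(C)(C)C)c(O[Si](C)(C)C(C)(C)C)ccc21 | intermediate

10 | (2R,3R,4R)-2-[3,4-bis(TBS-oxy)phenyl]-7,8-bis(TBS-oxy)chromane-3,4-diol (2,3-cis-3,4-cis) | O[C@@H]1c2ccc(O[Si](C)(C)C(C)(C)C)c(O[Si](C)(C)C(C)(C)C)c2O[C@H](c2ccc(O[Si](C)(C)C(C)(C)C)c(O[Si](C)(C)C(C)(C)C)c2)[C@@H]1O | intermediate

11 | 4-hydroxybenzaldehyde | O=Cc1ccc(O)cc1 | starting material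

12 | (E)-3-(4-hydroxyphenyl)-1-(2,3,4-trihydroxyphenyl)prop-2-en-1-one | O=C(/C=C/c1ccc(O)cc1)c1ccc(O)c(O)c1O | intermediate

13 | (E)-1-{5-[(2R,3R,4S)-2-[3,4-bis(TBS-oxy)phenyl]-7,8-bis(TBS-oxy)-3-hydroxychroman-4-yl]-2,3,4-trihydroxyphenyl}-3-(4-hydroxyphenyl)prop-2-en-1-one | O=C(/C=C/c1ccc(O)cc1)c1cc([C@H]2c3ccc(O[Si](C)(C)C(C)(C)C)c(O[Si](C)(C)C(C)(C)C)c3O[C@H](c3ccc(O[Si](C)(C)C(C)(C)C)c(O[Si](C)(C)C(C)(C)C)c3)[C@@H]2O)c(O)c(O)c1O | intermediate

14 | (E)-1-{5-[(2R,3R,4S)-2-(3,4-dihydroxyphenyl)-3,7,8-trihydroxychroman-4-yl]-2,3,4-trihydroxyphenyl}-3-(4-hydroxyphenyl)prop-2-en-1-one | O=C(/C=C/c1ccc(O)cc1)c1cc([C@H]2c3ccc(O)c(O)c3O[C@H](c3ccc(O)c(O)c3)[C@@H]2O)c(O)c(O)c1O | intermediate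

15 | (2S)-6-[(2R,3R,4S)-2-(3,4-dihydroxyphenyl)-3,7,8-trihydroxychroman-4-yl]-7,8-dihydroxy-2-(4-hydroxyphenyl)chroman-4-one | O=C1C[C@@H](c2ccc(O)cc2)Oc2c(O)c(O)c([C@H]3c4ccc(O)c(O)c4O[C@H](c4ccc(O)c(O)c4)[C@@H]3O)cc21 | intermediate

16 | hexakis-TBS ether of 15 (upper 7-, 8-, 3'-, 4'-oxygens and lower 8-, 4'-oxygens silylated; lower 7-hydroxyl and upper 3-hydroxyl free; lower 2S) | O=C1C[C@@H](c2ccc(O[Si](C)(C)C(C)(C)C)cc2)Oc2c(O[Si](C)(C)C(C)(C)C)c(O)c([C@H]3c4ccc(O[Si](C)(C)C(C)(C)C)c(O[Si](C)(C)C(C)(C)C)c4O[C@H](c4ccc(O[Si](C)(C)C(C)(C)C)c(O[Si](C)(C)C(C)(C)C)c4)[C@@H]3O)cc21 | intermediate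

17 | octakis-TBS ether of 15 (lower 2S; upper 2R,3R and formally 4R) | O=C1C[C@@H](c2ccc(O[Si](C)(C)C(C)(C)C)cc2)Oc2c(O[Si](C)(C)C(C)(C)C)c(O[Si](C)(C)C(C)(C)C)c([C@H]3c4ccc(O[Si](C)(C)C(C)(C)C)c(O[Si](C)(C)C(C)(C)C)c4O[C@H](c4ccc(O[Si](C)(C)C(C)(C)C)c(O[Si](C)(C)C(C)(C)C)c4)[C@@H]3O[Si](C)(C)C(C)(C)C)cc21 | intermediate

18 | 4-(trimethylsilyloxy)-2H-chromene (TMS enol ether) of 17 (lower 2S) | C[Si](C)(C)OC1=C[C@@H](c2ccc(O[Si](C)(C)C(C)(C)C)cc2)Oc2c(O[Si](C)(C)C(C)(C)C)c(O[Si](C)(C)C(C)(C)C)c([C@H]3c4ccc(O[Si](C)(C)C(C)(C)C)c(O[Si](C)(C)C(C)(C)C)c4O[C@H](c4ccc(O[Si](C)(C)C(C)(C)C)c(O[Si](C)(C)C(C)(C)C)c4)[C@@H]3O[Si](C)(C)C(C)(C)C)cc21 | intermediate (not isolated)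

19 | (2R,3R)-3-(trimethylsilyloxy) derivative of 17 (lower 2,3-trans) | O=C1[C@H](O[Si](C)(C)C)[C@@H](c2ccc(O[Si](C)(C)C(C)(C)C)cc2)Oc2c(O[Si](C)(C)C(C)(C)C)c(O[Si](C)(C)C(C)(C)C)c([C@H]3c4ccc(O[Si](C)(C)C(C)(C)C)c(O[Si](C)(C)C(C)(C)C)c4O[C@H](c4ccc(O[Si](C)(C)C(C)(C)C)c(O[Si](C)(C)C(C)(C)C)c4)[C@@H]3O[Si](C)(C)C(C)(C)C)cc21 | intermediate (not isolated)

20 | (2R,3R)-3-hydroxy derivative of 17 (lower 2,3-trans) | O=C1[C@H](O)[C@@H](c2ccc(O[Si](C)(C)C(C)(C)C)cc2)Oc2c(O[Si](C)(C)C(C)(C)C)c(O[Si](C)(C)C(C)(C)C)c([C@H]3c4ccc(O[Si](C)(C)C(C)(C)C)c(O[Si](C)(C)C(C)(C)C)c4O[C@H](c4ccc(O[Si](C)(C)C(C)(C)C)c(O[Si](C)(C)C(C)(C)C)c4)[C@@H]3O[Si](C)(C)C(C)(C)C)cc21 | intermediate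

21 | 4-nitrobenzoate of the C3 epimer of 20 (lower 2R,3S; 2,3-cis) | O=C1[C@@H](OC(=O)c2ccc(cc2)[N+](=O)[O-])[C@@H](c2ccc(O[Si](C)(C)C(C)(C)C)cc2)Oc2c(O[Si](C)(C)C(C)(C)C)c(O[Si](C)(C)C(C)(C)C)c([C@H]3c4ccc(O[Si](C)(C)C(C)(C)C)c(O[Si](C)(C)C(C)(C)C)c4O[C@H](c4ccc(O[Si](C)(C)C(C)(C)C)c(O[Si](C)(C)C(C)(C)C)c4)[C@@H]3O[Si](C)(C)C(C)(C)C)cc21 | intermediate

22 | octakis-TBS ether of 23 (seven phenolic oxygens and upper O3 silylated; lower 2R,3R,4R diol free) | CC(C)(C)[Si](C)(C)Oc1ccc([C@H]2Oc3c(cc([C@H]4c5ccc(O[Si](C)(C)C(C)(C)C)c(O[Si](C)(C)C(C)(C)C)c5O[C@H](c5ccc(O[Si](C)(C)C(C)(C)C)c(O[Si](C)(C)C(C)(C)C)c5)[C@@H]4O[Si](C)(C)C(C)(C)C)c(O[Si](C)(C)C(C)(C)C)c3O[Si](C)(C)C(C)(C)C)[C@@H](O)[C@H]2O)cc1 | intermediate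

23 | (2R,3R,4R)-6-[(2R,3R,4S)-2-(3,4-dihydroxyphenyl)-3,7,8-trihydroxychroman-4-yl]-2-(4-hydroxyphenyl)chromane-3,4,7,8-tetrol | Oc1ccc([C@H]2Oc3c(cc([C@H]4c5ccc(O)c(O)c5O[C@H](c5ccc(O)c(O)c5)[C@@H]4O)c(O)c3O)[C@@H](O)[C@H]2O)cc1 | target

## Step count and least certain steps

Total step count: 16. Longest linear sequence: 15 steps (1–6, then 8–16) from gallacetophenone 1; step 7 is a one-step side branch.

**Step 10 (key step, proposed new method).** The most likely failure is that the enzyme does not bind or turn over 14 because the C5' flavanyl group and the 3'-hydroxyl do not fit the cleft. The slow unselective background closure and air oxidation of the polyphenol would then compete over a long incubation. The fallback sets out from 14 and uses the classical weak-base chalcone–flavanone isomerisation (NaOAc, degassed EtOH/H2O, reflux). It gives 15 together with its C2 epimer, the (2R)-flavanone F1. Because the upper unit is a single enantiomer, the two are diastereomers and are separated by reversed-phase preparative chromatography. F1 is returned to the same conditions, where it re-equilibrates through 14. The fallback comes back to the route at 15.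

**Step 8.** The most likely failure is that the cation from 10 is captured faster by ring A of a second molecule of 10 or of 13 than by the acyl-deactivated ring of 12; O-alkylation that does not revert and acid-induced closure of the enone are further risks. The fallback sets out from 10 and moves the acyl group to a later stage. Alkylation of pyrogallol (tenfold excess, Sc(OTf)3), a far stronger nucleophile, would give the 4-(2,3,4-trihydroxyphenyl)flavan-3-ol F2. Hoesch acylation of its free pyrogallol ring (MeCN, ZnCl2, HCl, Et2O, 0 °C; then H2O, 60 °C) would give the acetophenone F3. Acid-mediated Claisen–Schmidt condensation of F3 with 11 (HCl in EtOH) comes back to the route at 13; any silyl ether lost on the way is inconsequential because step 9 follows.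

**Step 14.** The most likely failure on the dimer is incomplete activation of the hindered, hydrogen-bonded ketol, with ester formation under retention through an acyloxyphosphonium pathway. The fallback sets out from 20 and separates activation from substitution. Tf2O and pyridine (CH2Cl2, −40 °C) would give the triflate F4. CsOAc with 18-crown-6 in toluene would displace it with inversion to the cis-acetate F5. LiBH4 under the conditions of step 15 reduces the ketone and removes the acetate, and the fallback comes back at 22.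

**Step 5.** On the monomer the process judged most dangerous is loss of the activated C3 oxygen with 1,2-shift of the electron-rich 2-aryl group or elimination, followed by base-induced epimerisation of the cis ester. The fallback sets out from 8 and inverts C3 by oxidation and reduction, with no leaving group at C3. NaBH4 (THF/EtOH, −20 °C) would give the 2,3-trans-3,4-trans diol F6. Camphorsulfonic acid in MeOH would etherify only the benzylic position to give the 4-methyl ether F7. Dess–Martin periodinane would give the flavan-3-one F8. Li(s-Bu)3BH (THF, −78 °C) would add hydride opposite the 2-aryl and 4-methoxy groups to give the 2,3-cis alcohol F9. F9 is ionised at C4 under the conditions of step 8 in place of 10, and the fallback comes back at 13. The experience gained here decides between step 14 and its fallback before the dimer is made.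

**Step 11.** The most likely failure is that silylation does not stop uniformly at six groups, so that the steric discrimination among the phenols gives a mixture of silylation patterns that is hard to purify and characterise. The fallback sets out from 15 and relies on the difference between phenols and the secondary alcohol instead. Excess TBSCl with imidazole and DMAP in DMF at 40 °C would silylate every phenol and give the heptakis-TBS ether F10, in which only the upper 3-hydroxyl is free. TBSOTf and 2,6-lutidine as in step 12 then silylate that one position, and the fallback comes back at 17.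

**Step 2.** The most likely failure is poor acceptance of the 3'-hydroxylated chalcone together with oxidative loss of okanin at neutral pH. The fallback sets out from 3. Closure with NaOAc in degassed EtOH/H2O would give racemic isookanin F11, and silylation as in step 3 gives racemic 5. Preparative chromatography on a cellulose carbamate phase would separate 5 from its enantiomer F12, which is racemised with DBU through the chalcone and recycled. The fallback comes back at 5.

## Further compounds

F1 | step 10 | (2R)-6-[(2R,3R,4S)-2-(3,4-dihydroxyphenyl)-3,7,8-trihydroxychroman-4-yl]-7,8-dihydroxy-2-(4-hydroxyphenyl)chroman-4-one (C2 epimer of 15) | O=C1C[C@H](c2ccc(O)cc2)Oc2c(O)c(O)c([C@H]3c4ccc(O)c(O)c4O[C@H](c4ccc(O)c(O)c4)[C@@H]3O)cc21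

F2 | step 8 | (2R,3R,4S)-2-[3,4-bis(TBS-oxy)phenyl]-7,8-bis(TBS-oxy)-4-(2,3,4-trihydroxyphenyl)chroman-3-ol | Oc1ccc([C@H]2c3ccc(O[Si](C)(C)C(C)(C)C)c(O[Si](C)(C)C(C)(C)C)c3O[C@H](c3ccc(O[Si](C)(C)C(C)(C)C)c(O[Si](C)(C)C(C)(C)C)c3)[C@@H]2O)c(O)c1O

F3 | step 8 | 1-{5-[(2R,3R,4S)-2-[3,4-bis(TBS-oxy)phenyl]-7,8-bis(TBS-oxy)-3-hydroxychroman-4-yl]-2,3,4-trihydroxyphenyl}ethanone | CC(=O)c1cc([C@H]2c3ccc(O[Si](C)(C)C(C)(C)C)c(O[Si](C)(C)C(C)(C)C)c3O[C@H](c3ccc(O[Si](C)(C)C(C)(C)C)c(O[Si](C)(C)C(C)(C)C)c3)[C@@H]2O)c(O)c(O)c1O

F4 | step 14 | 3-O-triflate of 20 (lower 2,3-trans) | O=C1[C@H](OS(=O)(=O)C(F)(F)F)[C@@H](c2ccc(O[Si](C)(C)C(C)(C)C)cc2)Oc2c(O[Si](C)(C)C(C)(C)C)c(O[Si](C)(C)C(C)(C)C)c([C@H]3c4ccc(O[Si](C)(C)C(C)(C)C)c(O[Si](C)(C)C(C)(C)C)c4O[C@H](c4ccc(O[Si](C)(C)C(C)(C)C)c(O[Si](C)(C)C(C)(C)C)c4)[C@@H]3O[Si](C)(C)C(C)(C)C)cc21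

F5 | step 14 | 3-O-acetate of the C3 epimer of 20 (lower 2,3-cis) | O=C1[C@@H](OC(C)=O)[C@@H](c2ccc(O[Si](C)(C)C(C)(C)C)cc2)Oc2c(O[Si](C)(C)C(C)(C)C)c(O[Si](C)(C)C(C)(C)C)c([C@H]3c4ccc(O[Si](C)(C)C(C)(C)C)c(O[Si](C)(C)C(C)(C)C)c4O[C@H](c4ccc(O[Si](C)(C)C(C)(C)C)c(O[Si](C)(C)C(C)(C)C)c4)[C@@H]3O[Si](C)(C)C(C)(C)C)cc21

F6 | step 5 | (2R,3S,4R)-2-[3,4-bis(TBS-oxy)phenyl]-7,8-bis(TBS-oxy)chromane-3,4-diol (2,3-trans-3,4-trans) | O[C@@H]1c2ccc(O[Si](C)(C)C(C)(C)C)c(O[Si](C)(C)C(C)(C)C)c2O[C@H](c2ccc(O[Si](C)(C)C(C)(C)C)c(O[Si](C)(C)C(C)(C)C)c2)[C@H]1O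

F7 | step 5 | (2R,3S,4R)-2-[3,4-bis(TBS-oxy)phenyl]-7,8-bis(TBS-oxy)-4-methoxychroman-3-ol | CO[C@@H]1c2ccc(O[Si](C)(C)C(C)(C)C)c(O[Si](C)(C)C(C)(C)C)c2O[C@H](c2ccc(O[Si](C)(C)C(C)(C)C)c(O[Si](C)(C)C(C)(C)C)c2)[C@H]1O

F8 | step 5 | (2R,4R)-2-[3,4-bis(TBS-oxy)phenyl]-7,8-bis(TBS-oxy)-4-methoxychroman-3-one | CO[C@@H]1c2ccc(O[Si](C)(C)C(C)(C)C)c(O[Si](C)(C)C(C)(C)C)c2O[C@H](c2ccc(O[Si](C)(C)C(C)(C)C)c(O[Si](C)(C)C(C)(C)C)c2)C1=O

F9 | step 5 | (2R,3R,4R)-2-[3,4-bis(TBS-oxy)phenyl]-7,8-bis(TBS-oxy)-4-methoxychroman-3-ol (2,3-cis) | CO[C@@H]1c2ccc(O[Si](C)(C)C(C)(C)C)c(O[Si](C)(C)C(C)(C)C)c2O[C@H](c2ccc(O[Si](C)(C)C(C)(C)C)c(O[Si](C)(C)C(C)(C)C)c2)[C@@H]1O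

F10 | step 11 | heptakis-TBS ether of 15 (all seven phenolic oxygens silylated; upper 3-hydroxyl free; lower 2S) | O=C1C[C@@H](c2ccc(O[Si](C)(C)C(C)(C)C)cc2)Oc2c(O[Si](C)(C)C(C)(C)C)c(O[Si](C)(C)C(C)(C)C)c([C@H]3c4ccc(O[Si](C)(C)C(C)(C)C)c(O[Si](C)(C)C(C)(C)C)c4O[C@H](c4ccc(O[Si](C)(C)C(C)(C)C)c(O[Si](C)(C)C(C)(C)C)c4)[C@@H]3O)cc21

F11 | step 2 | racemic isookanin, 2-(3,4-dihydroxyphenyl)-7,8-dihydroxychroman-4-one (racemate) | O=C1CC(c2ccc(O)c(O)c2)Oc2c(O)c(O)ccc21

F12 | step 2 | (2R)-2-[3,4-bis(TBS-oxy)phenyl]-7,8-bis(TBS-oxy)chroman-4-one (enantiomer of 5) | O=C1C[C@H](c2ccc(O[Si](C)(C)C(C)(C)C)c(O[Si](C)(C)C(C)(C)C)c2)Oc2c(O[Si](C)(C)C(C)(C)C)c(O[Si](C)(C)C(C)(C)C)ccc21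

A1 | alternative 1 | 2,3-bis(benzyloxy)-6-{(4-methylphenylsulfonyl)[2,3,4-tris(benzyloxy)phenyl]methyl}phenol (racemic) | Oc1c(OCc2ccccc2)c(OCc2ccccc2)ccc1C(c1ccc(OCc2ccccc2)c(OCc2ccccc2)c1OCc1ccccc1)S(=O)(=O)c1ccc(C)cc1

A2 | alternative 1 | ortho-quinone methide from A1, 2,3-bis(benzyloxy)-6-[2,3,4-tris(benzyloxy)benzylidene]cyclohexa-2,4-dien-1-one | O=C1C(=Cc2ccc(OCc3ccccc3)c(OCc3ccccc3)c2OCc2ccccc2)C=CC(OCc2ccccc2)=C1OCc1ccccc1

A3 | alternative 1 | benzyloxyacetaldehyde | O=CCOCc1ccccc1

A4 | alternative 1 | 3,4-trans-3-benzyloxy-7,8-bis(benzyloxy)-4-[2,3,4-tris(benzyloxy)phenyl]chroman-2-ol (both C2 anomers) | c1ccccc1COc1c(OCc2ccccc2)c(OCc2ccccc2)ccc1[C@H]1c2ccc(OCc3ccccc3)c(OCc3ccccc3)c2OC(O)[C@@H]1OCc1ccccc1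

A5 | alternative 2 | tethered diyne: 1-[4-(benzyloxy)phenyl]-2,3-bis(TBS-oxy)pent-4-ynyl 2-(pinacolboryl)ethynyl ether, configured as lower C2–C4 of the target | c1ccccc1COc1ccc(cc1)[C@H]([C@H](O[Si](C)(C)C(C)(C)C)[C@H](O[Si](C)(C)C(C)(C)C)C#C)OC#CB1OC(C)(C)C(C)(C)O1

A6 | alternative 2 | upper 3-benzyloxy-7,8-bis(benzyloxy)-2-[3,4-bis(benzyloxy)phenyl]-4-[(triisopropylsilyloxy)ethynyl]chroman, configured as the upper unit | CC(C)[Si](C(C)C)(C(C)C)OC#C[C@H]1c2ccc(OCc3ccccc3)c(OCc3ccccc3)c2O[C@H](c2ccc(OCc3ccccc3)c(OCc3ccccc3)c2)[C@@H]1OCc1ccccc1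

A7 | alternative 2 | [Rh(cod)2]BF4, bis(1,5-cyclooctadiene)rhodium tetrafluoroborate | [Rh+].C1=CCCC=CCC1.C1=CCCC=CCC1.F[B-](F)(F)F

A8 | alternative 2 | protected dimer with C8 pinacol boronate and C7 triisopropylsilyl ether on lower ring A | c1ccccc1COc1ccc([C@H]2Oc3c(cc([C@H]4c5ccc(OCc6ccccc6)c(OCc6ccccc6)c5O[C@H](c5ccc(OCc6ccccc6)c(OCc6ccccc6)c5)[C@@H]4OCc4ccccc4)c(O[Si](C(C)C)(C(C)C)C(C)C)c3B3OC(C)(C)C(C)(C)O3)[C@@H](O[Si](C)(C)C(C)(C)C)[C@H]2O[Si](C)(C)C(C)(C)C)cc1

A9 | alternative 3 | 6,7-bis(benzyloxy)-3-[2,3,4-tris(benzyloxy)phenyl]indan-1-one | c1ccccc1COc1c(OCc2ccccc2)c(OCc2ccccc2)ccc1[C@@H]1CC(=O)c2c(OCc3ccccc3)c(OCc3ccccc3)ccc21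

A10 | alternative 3 | 7,8-bis(benzyloxy)-4-[2,3,4-tris(benzyloxy)phenyl]chroman-2-one | c1ccccc1COc1c(OCc2ccccc2)c(OCc2ccccc2)ccc1[C@@H]1CC(=O)Oc2c(OCc3ccccc3)c(OCc3ccccc3)ccc21
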